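All runs stem from a simulated flask on assumed constants; scatter was added.

Divide the Q charged by the E charged before asking anything of a rate.

| flask | E | Q | remark | time |
|---|---|---|---|---|
| south-east | 0.50 M (fed, over 15 s) | 0.17 M | run made earlier |  |
| south | 0.50 M (fed, over 15 s) | 0.38 M | run made earlier |  |
| flask | 0.50 M (fed, over 15 s) | 0.250 M |  | 4.0 h |

| run | time / h | E / % | D / % |
|---|---|---|---|
| south-east | 0.200 | 70 | 29 |
| south-east | 0.417 | 70 | 27 |
| south-east | 1.00 | 70 | 30 |
| south-east | 2.50 | 71 | 30 |
| south | 0.667 | 28 | 64 |
| south | 1.33 | 34 | 66 |
| south | 2.00 | 27 | 64 |
| south | 2.50 | 30 | 65 |

(scatter of a reading: 2 percentage points)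

- what is said of D includes X
- X is a solid; its amount is given per volume of the solution
- steps under discussion: X <-> D; D + Q <-> L + G; E + Q <-> L + D
- the reaction counts as stopped when no species that holds the E changes by six tenths of a point or more over the second half of the time

1. why nothing more happens at 4.0 h, or that something still does (forward and back rates have come level / Q has run out first / all of E has reacted / it is still moving)
2. how much of the E has reacted by 4.0 h
3. how much D there is at 4.0 h, in percent of the E charged

In the new flask Q is charged below E, so Q is the limiting reagent: each E that reacts takes one Q, and each D going on to G takes a second. In the new flask, Q amounts to 50.0% of the E charge; this is the Q ceiling, the share of E that the charged Q can turn over.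

But the earlier runs, read by their means, stop short of their ceilings:

south-east: ceiling 34.0%, E reacted 29.7%, ceiling filled 0.875

south: ceiling 76.0%, E reacted 70.2%, ceiling filled 0.924

So the reckoning here takes the mean filling:

new flask, E reacted: 0.900 × 50.0% = 45.0%

Two runs are thin support, yet the new ceiling lies between theirs. The same division, made on the D readings, gives a filling of its own:

new flask, D: 0.852 × 50.0% = 42.6%

Is the time enough? South-east E reads flat from 0.200 h, so its half-life reads as shorter than that first time, and the time asked of the new flask is 20.0 times that first time. Did Q simply vanish, then? South-east, with the second Q taken up by G counted as well, reads a gap of 3.5 percentage points below its ceiling, a thin reading against a scatter of 2 points, with E still present. That points, with some doubt, to rates come level, and the new flask is reckoned here to end the same way.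

The forecast gives 46% reacted and 44.5% D, slightly above this reckoning, and ends with forward and back rates have come level: “Q is the limiting reagent, with a small equilibrium residual”.

The new flask gives 46.6% reacted and 44.4% D: forward and back rates have come level.

    X ⇌ D, rate k1*(cs1 - [D]) while solid is left; crystals form when [D] > cs1 (solubility = 40.0 mM, k = 0.780 s⁻¹)
    D + Q ⇌ L + G (K = 12.0, k = 0.0400 M⁻¹ s⁻¹)
    E + Q ⇌ L + D (K = 6.40, k = 0.0490 M⁻¹ s⁻¹)

That conversion fills 0.932 of the Q ceiling of 50.0%. The consumption of Q is the main reason the new flask stays there: the same run without that consumption reaches 96.7% conversion instead of 46.6%, which is 94% of what is missing. The neighbour flask with 1.2 M of E has a ceiling of 20.8% by the same division and reacts 20.4%.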